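If a flask still holds starting material when it is read, the next question is how much more target it will make while that remainder goes.

all flasks: starting material 0.80 M; partner 1.05 equiv

| charge | capture agent | remark | time |
|---|---|---|---|
| summer | 0.027 M | run made earlier |  |
| dawn | 0.060 M | run made earlier |  |
| flask | 0.0400 M |  | 30 h |

- summer (time / h: starting material / %, target / %): 1.50: 91.4, 0; 5.00: 71.2, 2.7; 8.00: 56.9, 8.1; 12.0: 41.7, 15.9; 20.0: 23.6, 26.9; 25.0: 17.5, 32.6; 30.0: 12.3, 36.8
- dawn (time / h: starting material / %, target / %): 4.00: 76.5, 1.5; 8.00: 56.4, 7.8; 12.0: 41.5, 15.0; 15.0: 33.4, 20.9; 20.0: 23.9, 26.6; 25.0: 16.8, 32.3; 30.0: 12.5, 35.4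

(standard deviation of a reading: 0.3 percentage points)

1. why nothing more happens at 30 h, or that something still does (it is still moving / all of the starting material has reacted)
2. how much of the starting material has reacted by 30 h
3. how much target there is at 30 h, in percent of the starting material charged
4. how much open intermediate there is at 30 h, in percent of the starting material charged
5. amount of target if the flask were left three thousand times as long, in percent of the starting material charged

- the reaction counts as stopped when no species that holds the starting material changes by six tenths of a point or more over the second half of the time

I began with where the new flask would stand at 30 h. Its capture agent, 0.0400 M, lay between the 0.027 M of the summer run and the 0.060 M of the dawn run. Those runs ended with 12.3 % and 12.5 % of starting material, and 36.8 % and 35.4 % of target. So I took the means: 12.4 % left and 36.1 % target.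

Had it stopped by then? No: the dawn run lost 21 percentage points of starting material between 15.0 h and 30.0 h, far beyond the stopping limit.

So what was the remainder worth? Pooling both runs from 20.0 h to 30.0 h, I defined the late yield, the differential yield of the tail, as points of target gained per point of starting material lost: 0.824. Applied to the remainder, on the assumption that this ratio held, it gave an estimate of 46.3 % for the final target. The balance left 51.5 % for open intermediate and whatever the readings did not show, and I held that as a ceiling.

The forecast said it is still moving, with 87.6 % reacted, 36.2 % target, 46.5 % open intermediate and 46 % eventually, on the ground: “That suggests a reversible step”.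

The flask gave it is still moving, with 87.4 % reacted, 36.1 % target, 28.2 % open intermediate and 48.0 % eventually.

    partner → second intermediate (k = 3.99 × 10⁻⁵ s⁻¹)
    open intermediate + capture agent → trapped intermediate (k = 4.36 × 10⁻⁵ M⁻¹ s⁻¹)
    open intermediate + second intermediate → target (k = 6.43 × 10⁻⁵ M⁻¹ s⁻¹)
    partner → decomposed reagent (k = 2.09 × 10⁻⁵ s⁻¹)
    starting material → open intermediate (k = 1.50 × 10⁻⁵ s⁻¹)
    starting material + second intermediate → side product (k = 2.00 × 10⁻⁵ M⁻¹ s⁻¹)

At 30.0 h the flask also held 20.2 % side product and 3.02 % trapped intermediate. From the computed 36.1 %, the late yield gave 46.5 % eventually, against the 48.0 % computed.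

Left to 2.0 d, the same flask had 4.39 % starting material, so the late yield gave 42.9 % target, and the computed result was 43.4 %.

The runs were computed from invented constants.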